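# Rabdosiin: synthesis plan

## The problem

Rabdosiin (15) is a trans-1-aryl-1,2-dihydronaphthalene-2,3-dicarboxylic acid. Ring A is the benzo ring C4a–C8a with OH on C6 and C7. Ring B is C1–C4, C4a, C8a with C3=C4. Ring C is the 3,4-dihydroxyphenyl group on C1. Both carboxyl groups are esterified with the hydroxyl group of (R)-3-(3,4-dihydroxyphenyl)lactic acid.

The SMILES string reads 1R,2S (ring C and the C2 carboxyl group trans) and R at both lactate carbons.

A synthesis has to close ring B between two electron-rich arenes and set C1 and C2 in both the relative and the absolute sense. C1–H is doubly benzylic and C2–H is allylic and alpha to an ester, so base, oxidants or long exposure to acid lead to double-bond migration, epimerisation or the naphthalene.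

The two ester links join neighbouring, hindered carboxyl groups to secondary alcohols that are themselves alpha to a carboxyl group. Late esterification would therefore be slow and would put C2 and the lactate centres at risk.

Four catechols, two free acids, two ester links and the cinnamate-type C3=C4 bond exclude hydrogenolysis, strong base and hard Lewis acids in the last step.

The two lactate carbons can be bought. They lie three bonds from C2 and C3 and can act on them only through the conformation of the ester groups. C2, once set, controls C1 directly (trans) in any closure through a C1 cation.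

The feature that opens the plan is a hidden twofold symmetry:
- C1 and C4 are both benzylic carbons para to a phenolic oxygen (C1 to O-4′ of ring C, C4 through C4a to O-7 of ring A).
- Rings A and C are the same 3,4-dioxygenated phenyl group.
- C2 and C3 carry the same ester.
- The chain C1–C2–C3–C4 is therefore a twofold-symmetric unit ArCH–CH(CO2R*)–CH(CO2R*)–CHAr, formally a fumarate between two ArCH groups. The sense of the trans pair C2/C3 is its only independent stereochemical information.

## Retrosynthesis

**Protecting groups, 15 from 14.** No skeletal bond is cut. The eight phenolic and two carboxylic O–H bonds of 15 become O–allyl bonds in 14. Benzyl groups would call for hydrogenolysis, which endangers C3=C4. Methyl ethers would call for boron halides, which endanger the ester links. Silyl groups would call for basic fluoride. One kind of group on all ten positions allows a single mild last step, and each building block can be protected in one operation. The forward reaction has to pass ten allyl groups to a soft nucleophile under nearly neutral conditions.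

**Ring B, 14 from 12 through 13.** The bond C1–C8a is cut, C3=C4 is rehydrated (tetralol 13), and the C4 oxygen is tied to C1. The result is the 2,5-diaryltetrahydrofuran-3,4-dicarboxylate 12. Against the neighbouring cuts (C4–C4a, or C2–C3 as in the biogenesis), this one makes C1 and C4 equivalent, turns rings A and C into two copies of one aryl group, and brings out the twofold axis.

Of the four ring stereocentres of 12, the two aryl-bearing ones are erased on the way to 14: one by ionisation, one by dehydration. One succinate carbon becomes sp2. Because of the twofold axis it does not matter which one. Only the (3R,4R) configuration is therefore asked of 12. The forward reaction has to ionise a benzylic C–O bond, close ring B trans to the C2 ester, and dehydrate.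

**Tetrahydrofuran, 12 from 11 and 4.** C1–C2 and C3–C4 are cut in one retro-[3+2] step, giving carbonyl ylide 11 and fumarate 4. The target falls into its C4 diacid core with both side chains on one side and its two ArCH units on the other. Both partners are symmetric, so there is no regiochemistry. The hindered ester links of the target are already present in 4, where they are made on an unhindered fumaroyl unit. The side chains are alpha-acyloxy esters of the lactate type, the kind of chiral ester that steers additions to fumarates. Here they are part of the target and are never removed. The forward reaction has to add suprafacially to one face of 4.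

**Ylide, 11 from 10.** Closing the C–C bond of 11 gives the symmetric oxirane 10. Ring strain pays for the C–C cleavage after one-electron oxidation. The electron-rich aryl groups that make the target fragile make this oxidation easy. Both stereocentres of 10 vanish in the planar ylide, so 10 may be racemic and of either relative configuration.

**Fumarate, 4 from 2 and 3; 2 from 1.** Two acyl C–O bonds are cut, giving fumaryl chloride 3 and two molecules of alcohol 2. Alcohol 2 is the threefold O-allylated form of the chiral-pool salt 1, which supplies both lactate stereocentres.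

**Oxirane, 10 from 6 and 8 through 9; 8 from 7, 7 from 6, 6 from 5.** One C–C and one C–O bond of the oxirane are cut, giving aldehyde 6 and the benzylide 9 of sulfonium salt 8. Both halves come from the same aldehyde 6, made by O-allylation of 5. The branch therefore has one starting material and no stereochemical demand.

## Roads not taken

**Alternative 1:** (the most obvious, biomimetic) cut C2–C3 and C1–C8a.
- Forward key step: one-electron oxidation of rosmarinic acid A1 (FeCl3, Ag2O or an oxidase) would couple two radicals at their beta carbons. The product is the bis(quinone methide) A2, which closes ring B and tautomerises.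
- The spin of the radical is spread over O-4, C5 and the beta carbon, so several coupling modes compete.
- All four catechols, the lactate arenes included, are oxidisable to o-quinones, and the product is oxidised more easily than A1.
- The racemic and meso modes of coupling are decided in an open transition state far from the lactate centres.
- In the chosen plan no oxidant meets a free catechol. The trans pair C2/C3 follows from alkene geometry, and only one face selection remains.

**Alternative 2:** cut both ester C–O bonds first, then C1–C8a.
- Forward key step: double Stobbe condensation of 6 leads to the (E,E)-dibenzylidenesuccinic acid A3. Strong acid, or light (6π closure and hydrogen shift), closes ring B to the diacid A4. Two esterifications with 2 follow.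
- A3 has no stereocentre and its helical forms interconvert. A4 is therefore racemic unless an extra auxiliary is put on and taken off.
- The two ester links would then have to be made on neighbouring hindered carboxyl groups, where anhydride formation and enolisation at C2 threaten.
- The chosen plan makes these links first and uses them as the stereocontrol element.

**Alternative 3:** cut the same bonds C1–C2 and C3–C4 but leave C1–C8a in place.
- Forward key step: photoenolisation of the 2-benzylbenzaldehyde A5 gives the hydroxy-o-quinodimethane A6. Its Diels–Alder reaction with 4 would give 13 directly.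
- C1 is fixed in the cycloaddition itself. One ester of 4 must lie endo and the other exo.
- With the face of 4 given, only the orientation that puts the ester next to the carbinol carbon endo leads to 1R. The other orientation gives the 1,2-cis adduct A7 with the wrong, uncorrectable C1.
- A5 is unsymmetric and takes more steps than 10.
- In the chosen plan C1 is set after C2 and by C2, so orientation and aryl epimers do not matter.

Key step: step 7

Assumption: sodium (R)-3-(3,4-dihydroxyphenyl)lactate (1, danshensu sodium salt) is taken as a commercial, enantiopure chiral-pool material. The ring B numbering of the target (C1–C4, C4a, C8a) is used for its precursors.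

## Steps

Step 1
Reactants: 1 sodium (R)-3-(3,4-dihydroxyphenyl)lactate
Product: 2 allyl (2R)-3-[3,4-bis(allyloxy)phenyl]-2-hydroxypropanoate
Conditions: allyl bromide (3.5 equiv), K2CO3 (3 equiv), DMF, rt, Ar
Reagents that add atoms: allyl bromide C=CCBr
Why: Williamson ether synthesis and carboxylate O-alkylation; K2CO3 ionises only the two phenols beside the carboxylate, so the much less acidic secondary alcohol stays free and the stereocentre is not touched.

Step 2
Reactants: 2 allyl (2R)-3-[3,4-bis(allyloxy)phenyl]-2-hydroxypropanoate (2 equiv); 3 fumaryl chloride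
Product: 4 bis[(1R)-1-(allyloxycarbonyl)-2-(3,4-bis(allyloxy)phenyl)ethyl] fumarate
Conditions: pyridine (2.5 equiv), DMAP (10 mol %), CH2Cl2, 0 °C to rt
Reagents that add atoms: none
Why: Twofold acylation of a secondary alcohol by a bis(acid chloride) under nucleophilic catalysis; the weak base leaves the alpha-acyloxy ester centres and the E geometry intact, and both ester links of the target are made on an unhindered acyl unit.

Step 3
Reactants: 5 3,4-dihydroxybenzaldehyde
Product: 6 3,4-bis(allyloxy)benzaldehyde
Conditions: allyl bromide (2.5 equiv), K2CO3 (2.5 equiv), DMF, rt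
Reagents that add atoms: allyl bromide C=CCBr
Why: Williamson ether synthesis on both phenols; the aldehyde is inert to these conditions.

Step 4
Reactants: 6 3,4-bis(allyloxy)benzaldehyde
Product: 7 3,4-bis(allyloxy)benzyl alcohol
Conditions: NaBH4, MeOH, 0 °C
Reagents that add atoms: none
Why: Borohydride reduction of an aromatic aldehyde; allyl ethers are not affected.

Step 5
Reactants: 7 3,4-bis(allyloxy)benzyl alcohol
Product: 8 1-[3,4-bis(allyloxy)benzyl]tetrahydrothiophenium tetrafluoroborate
Conditions: tetrahydrothiophene (2 equiv), HBF4 (48 % aq., 1.1 equiv), MeCN, rt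
Reagents that add atoms: tetrahydrothiophene C1CCSC1; tetrafluoroboric acid [H+].F[B-](F)(F)F
Why: SN1 substitution; the acid ionises the 4-alkoxybenzyl alcohol, the sulfide traps the cation, and the non-nucleophilic counter-ion gives a stable salt.

Step 6
Reactants: 8 1-[3,4-bis(allyloxy)benzyl]tetrahydrothiophenium tetrafluoroborate; 6 3,4-bis(allyloxy)benzaldehyde
Product: 10 (±)-trans-2,3-bis[3,4-bis(allyloxy)phenyl]oxirane, via sulfonium ylide 9 (not isolated)
Conditions: KOH (powder, 2 equiv), MeCN/H2O 9:1, 0 °C to rt; isolation on base-washed alumina
Reagents that add atoms: none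
Why: Corey–Chaykovsky-type epoxidation with a semi-stabilised benzylide; reversible betaine formation favours the anti betaine and hence the trans oxirane. The configuration of 10 is of no consequence, since both centres vanish in 11.

Step 7
Reactants: 4 bis[(1R)-1-(allyloxycarbonyl)-2-(3,4-bis(allyloxy)phenyl)ethyl] fumarate; 10 (±)-trans-2,3-bis[3,4-bis(allyloxy)phenyl]oxirane (1.2 equiv)
Product: 14 deca-O-allylrabdosiin = bis[(1R)-1-(allyloxycarbonyl)-2-(3,4-bis(allyloxy)phenyl)ethyl] (1R,2S)-6,7-bis(allyloxy)-1-[3,4-bis(allyloxy)phenyl]-1,2-dihydronaphthalene-2,3-dicarboxylate, via carbonyl ylide 11 (not isolated), via tetrahydrofuran diester 12 (not isolated), via tetralol 13 (not isolated)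
Conditions: 4-mesityl-2,6-diphenylpyrylium tetrafluoroborate (5 mol %), blue LED (455 nm), CH2Cl2, −20 °C, Ar; then CF3SO3H (0.3 equiv), −20 to 0 °C
Reagents that add atoms: none
Why: The excited pyrylium salt takes one electron from oxirane 10, ring strain drives C–C scission of the radical cation, and back electron transfer gives the planar, achiral carbonyl ylide 11, which adds as a nucleophilic 4π dipole to the electron-poor C=C bond of 4; the closest known reaction type is the electron-transfer-sensitised [3+2] cycloaddition of 2,3-diaryloxiranes with fumarates to 2,5-diaryltetrahydrofuran-3,4-dicarboxylates. The tetrahydrofuran ring closes in a concerted suprafacial [π4s+π2s] mode that forms C1–C2 and C3–C4 and carries the E geometry of 4 into the trans pair C2/C3. The absolute sense of this pair is controlled by the two bought lactate centres: with each ester in the Z form, its carbinol C–H eclipsing the C=O group and the enoate s-cis, the twofold axis of 4 places both 3,4-bis(allyloxy)benzyl arms over the Re,Re face, where they can stack on the fumarate, so 11 should add to the Si,Si face and give (3R,4R)-12, which is 2R,3R in ring B numbering; the same conformational model accounts for the sense of induction of lactate- and mandelate-type fumarates in cycloadditions. The aryl-bearing carbons of 12 arise as epimer mixtures, which is of no consequence. CF3SO3H then ionises either benzylic C–O bond to a 4-allyloxybenzyl cation (C1), and the aryl group on the other benzylic carbon attacks through its position para to the 3-allyloxy group, closing ring B in a 6-exo Friedel–Crafts alkylation (C1–C8a), as known for the acid-induced change of 2,5-diaryltetrahydrofuran lignans into aryltetralins and aryldihydronaphthalenes. C1 is controlled by C2: in the chair-like transition state both ester groups and ring C lie pseudo-equatorial, so ring C ends up trans to the C2 ester (1R from 2S). E1 dehydration of the 4-alkoxybenzylic alcohol 13 gives the conjugated C3=C4 bond and deletes C3 and C4, and because the succinate pair is twofold symmetric and both aryl groups are the same, both modes of ionisation and all aryl epimers of 12 converge on 14. The step needs face selectivity at 4 (secured by two arms acting on the same face), chemoselectivity of 11 for the fumarate over the allyl C=C bonds (secured by the nucleophilic character of the ylide), and ring closure faster than a twofold proton loss that would erase C2 (secured by the activated arene position held six atoms from C1).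

Step 8
Reactants: 14 deca-O-allylrabdosiin
Product: 15 rabdosiin
Conditions: Pd(PPh3)4 (20 mol %), morpholine (30 equiv), THF, rt, Ar; then 1 M HCl work-up, reversed-phase purification
Reagents that add atoms: none
Why: Tsuji–Trost-type allyl transfer; zerovalent palladium ionises aryl allyl ethers and allyl esters to π-allyl complexes of divalent palladium, and morpholine intercepts them. The secondary alkyl ester links, C3=C4 and all four stereocentres are not addressed by these nearly neutral conditions, which have close precedent in the unmasking of caffeic ester polyphenols.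

## Compound list

1 | sodium (R)-3-(3,4-dihydroxyphenyl)lactate (danshensu sodium salt) | O[C@H](Cc1ccc(O)c(O)c1)C(=O)[O-].[Na+] | starting material
2 | allyl (2R)-3-[3,4-bis(allyloxy)phenyl]-2-hydroxypropanoate | O[C@H](Cc1ccc(OCC=C)c(OCC=C)c1)C(=O)OCC=C | intermediate
3 | fumaryl chloride | O=C(Cl)/C=C/C(=O)Cl | starting material
4 | bis[(1R)-1-(allyloxycarbonyl)-2-(3,4-bis(allyloxy)phenyl)ethyl] fumarate | C=CCOC(=O)[C@@H](Cc1ccc(OCC=C)c(OCC=C)c1)OC(=O)/C=C/C(=O)O[C@H](Cc1ccc(OCC=C)c(OCC=C)c1)C(=O)OCC=C | intermediate
5 | 3,4-dihydroxybenzaldehyde | O=Cc1ccc(O)c(O)c1 | starting material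
6 | 3,4-bis(allyloxy)benzaldehyde | O=Cc1ccc(OCC=C)c(OCC=C)c1 | intermediate
7 | 3,4-bis(allyloxy)benzyl alcohol | OCc1ccc(OCC=C)c(OCC=C)c1 | intermediate
8 | 1-[3,4-bis(allyloxy)benzyl]tetrahydrothiophenium tetrafluoroborate | C=CCOc1ccc(C[S+]2CCCC2)cc1OCC=C.F[B-](F)(F)F | intermediate
9 | tetrahydrothiophenium 3,4-bis(allyloxy)benzylide (not isolated) | C=CCOc1ccc([CH-][S+]2CCCC2)cc1OCC=C | intermediate
10 | (±)-trans-2,3-bis[3,4-bis(allyloxy)phenyl]oxirane (racemic, the 2S,3S enantiomer drawn) | C=CCOc1ccc([C@@H]2O[C@H]2c2ccc(OCC=C)c(OCC=C)c2)cc1OCC=C | intermediate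
11 | bis[3,4-bis(allyloxy)phenyl] carbonyl ylide (not isolated) | C=CCOc1ccc(C=[O+][CH-]c2ccc(OCC=C)c(OCC=C)c2)cc1OCC=C | intermediate
12 | bis[(1R)-1-(allyloxycarbonyl)-2-(3,4-bis(allyloxy)phenyl)ethyl] (3R,4R)-2,5-bis[3,4-bis(allyloxy)phenyl]tetrahydrofuran-3,4-dicarboxylate, epimer mixture at C2 and C5 (not isolated) | O1C(c2ccc(OCC=C)c(OCC=C)c2)[C@H](C(=O)O[C@H](Cc2ccc(OCC=C)c(OCC=C)c2)C(=O)OCC=C)[C@@H](C(=O)O[C@H](Cc2ccc(OCC=C)c(OCC=C)c2)C(=O)OCC=C)C1c1ccc(OCC=C)c(OCC=C)c1 | intermediate
13 | bis[(1R)-1-(allyloxycarbonyl)-2-(3,4-bis(allyloxy)phenyl)ethyl] (1R,2S,3R)-6,7-bis(allyloxy)-1-[3,4-bis(allyloxy)phenyl]-4-hydroxy-1,2,3,4-tetrahydronaphthalene-2,3-dicarboxylate, epimer mixture at C4 (not isolated) | OC1c2cc(OCC=C)c(OCC=C)cc2[C@@H](c2ccc(OCC=C)c(OCC=C)c2)[C@H](C(=O)O[C@H](Cc2ccc(OCC=C)c(OCC=C)c2)C(=O)OCC=C)[C@H]1C(=O)O[C@H](Cc1ccc(OCC=C)c(OCC=C)c1)C(=O)OCC=C | intermediate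
14 | deca-O-allylrabdosiin, (1R,2S) core, R at both lactate carbons | O=C(O[C@H](Cc1ccc(OCC=C)c(OCC=C)c1)C(=O)OCC=C)C1=Cc2cc(OCC=C)c(OCC=C)cc2[C@@H](c2ccc(OCC=C)c(OCC=C)c2)[C@@H]1C(=O)O[C@H](Cc1ccc(OCC=C)c(OCC=C)c1)C(=O)OCC=C | intermediate
15 | rabdosiin | O=C(O[C@H](Cc1ccc(O)c(O)c1)C(=O)O)C1=Cc2cc(O)c(O)cc2[C@@H](c2ccc(O)c(O)c2)[C@@H]1C(=O)O[C@H](Cc1ccc(O)c(O)c1)C(=O)O | target

## Step count and risks

Total step count: 8. Longest linear sequence: 6 steps (5 → 6 → 7 → 8 → 10 → 14 → 15). The second branch (1 → 2 → 4) joins at step 7.

**Step 7 (key step).** The most likely failure is poor facial selectivity at the fumarate. The lactate centres lie three bonds from the reacting carbons. Rotation about the C(sp2)–C(=O) bonds from s-cis to s-trans exchanges the shielded face, and a polar medium weakens the stacking of the arms.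

The fallback sets the succinate pair by auxiliary control and reaches the same C1 cation by hydride abstraction. It sets out from 6 and 2 and comes back at 14.
- Reductive condensation of 6 with Meldrum's acid in HCO2H/Et3N gives 3-[3,4-bis(allyloxy)phenyl]propanoic acid F1.
- F1 is bound (pivaloyl chloride, Et3N, LiCl) to (R)-4-benzyloxazolidin-2-one as the imide (4R)-4-benzyl-3-{3-[3,4-bis(allyloxy)phenyl]propanoyl}oxazolidin-2-one F2.
- Oxidative homocoupling of its lithium enolate (LDA, THF, −78 °C, then CuCl2) joins two enolates, each on the face away from the benzyl group of the auxiliary. This gives the (2S,3S)-2,3-bis[3,4-bis(allyloxy)benzyl]succinyl bis-imide F3.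
- LiOH/H2O2 releases (2S,3S)-2,3-bis[3,4-bis(allyloxy)benzyl]succinic acid F4.
- Carbodiimide/DMAP esterification with two equivalents of 2 gives the bis(lactate) diester F5.
- DDQ (2 equiv) in CH2Cl2/CF3CO2H at 0 °C abstracts hydride from one benzylic CH2 group, and ring B closes trans to the C2 ester as in step 7. A second hydride abstraction at C4 with loss of H3 leads to 14.

**Step 8.** The most likely failures are incomplete tenfold allyl transfer, C-allylation of the liberated catechols by the π-allyl complex, and air oxidation of catecholates in the amine medium.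

The fallback separates bond migration from cleavage. It sets out from 14 and comes back at 15.
- [Ir(cod)(PMePh2)2]PF6 (activated with H2, then degassed) in THF isomerises all allyl groups to prop-1-enyl groups, giving deca-O-[(E)-prop-1-enyl]rabdosiin F8.
- Its enol ethers and enol esters are hydrolysed by dilute HCl in aqueous acetone. This acidic medium keeps the catechols protonated.

**Step 6.** The most likely failure is acid-induced ring opening or Meinwald rearrangement of the very electron-rich oxirane during work-up and chromatography, together with slow ylide addition to the electron-rich aldehyde.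

The fallback replaces ylide epoxidation by olefination and neutral oxygen transfer. It sets out from 7 and 6 and comes back at 10.
- P(OEt)3 and ZnI2 in toluene convert 7 into diethyl [3,4-bis(allyloxy)benzyl]phosphonate F6.
- Horner–Wadsworth–Emmons reaction with 6 (NaH, THF) gives (E)-3,3′,4,4′-tetrakis(allyloxy)stilbene F7.
- One equivalent of dimethyldioxirane in acetone at −20 °C epoxidises the electron-rich central C=C bond in preference to the terminal allyl groups.
- Evaporation leaves 10 ready for step 7 without chromatography.

## Further compounds

F1 | step 7 | 3-[3,4-bis(allyloxy)phenyl]propanoic acid | OC(=O)CCc1ccc(OCC=C)c(OCC=C)c1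
F2 | step 7 | (4R)-4-benzyl-3-{3-[3,4-bis(allyloxy)phenyl]propanoyl}oxazolidin-2-one | O=C(CCc1ccc(OCC=C)c(OCC=C)c1)N1[C@H](Cc2ccccc2)COC1=O
F3 | step 7 | (2S,3S)-2,3-bis[3,4-bis(allyloxy)benzyl]succinyl bis[(4R)-4-benzyloxazolidin-2-one] imide | O=C([C@@H](Cc1ccc(OCC=C)c(OCC=C)c1)[C@H](Cc1ccc(OCC=C)c(OCC=C)c1)C(=O)N1[C@H](Cc2ccccc2)COC1=O)N1[C@H](Cc2ccccc2)COC1=O
F4 | step 7 | (2S,3S)-2,3-bis[3,4-bis(allyloxy)benzyl]succinic acid | OC(=O)[C@@H](Cc1ccc(OCC=C)c(OCC=C)c1)[C@H](Cc1ccc(OCC=C)c(OCC=C)c1)C(=O)O
F5 | step 7 | bis[(1R)-1-(allyloxycarbonyl)-2-(3,4-bis(allyloxy)phenyl)ethyl] (2S,3S)-2,3-bis[3,4-bis(allyloxy)benzyl]succinate | C=CCOC(=O)[C@@H](Cc1ccc(OCC=C)c(OCC=C)c1)OC(=O)[C@@H](Cc1ccc(OCC=C)c(OCC=C)c1)[C@H](Cc1ccc(OCC=C)c(OCC=C)c1)C(=O)O[C@H](Cc1ccc(OCC=C)c(OCC=C)c1)C(=O)OCC=C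
F6 | step 6 | diethyl [3,4-bis(allyloxy)benzyl]phosphonate | CCOP(=O)(Cc1ccc(OCC=C)c(OCC=C)c1)OCC
F7 | step 6 | (E)-3,3′,4,4′-tetrakis(allyloxy)stilbene | C=CCOc1ccc(/C=C/c2ccc(OCC=C)c(OCC=C)c2)cc1OCC=C
F8 | step 8 | deca-O-[(E)-prop-1-enyl]rabdosiin | O=C(O[C@H](Cc1ccc(O/C=C/C)c(O/C=C/C)c1)C(=O)O/C=C/C)C1=Cc2cc(O/C=C/C)c(O/C=C/C)cc2[C@@H](c2ccc(O/C=C/C)c(O/C=C/C)c2)[C@@H]1C(=O)O[C@H](Cc1ccc(O/C=C/C)c(O/C=C/C)c1)C(=O)O/C=C/C
A1 | alternative 1 | (R)-rosmarinic acid | O=C(/C=C/c1ccc(O)c(O)c1)O[C@H](Cc1ccc(O)c(O)c1)C(=O)O
A2 | alternative 1 | beta,beta′-coupled bis(p-quinone methide) of rosmarinic acid (new centres and exocyclic alkenes undefined) | O=C1C=CC(=CC(C(=O)O[C@H](Cc2ccc(O)c(O)c2)C(=O)O)C(C=C2C=CC(=O)C(O)=C2)C(=O)O[C@H](Cc2ccc(O)c(O)c2)C(=O)O)C=C1O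
A3 | alternative 2 | (E,E)-2,3-bis[3,4-bis(allyloxy)benzylidene]succinic acid | OC(=O)/C(=C/c1ccc(OCC=C)c(OCC=C)c1)C(=C\c1ccc(OCC=C)c(OCC=C)c1)/C(=O)O
A4 | alternative 2 | (±)-trans-6,7-bis(allyloxy)-1-[3,4-bis(allyloxy)phenyl]-1,2-dihydronaphthalene-2,3-dicarboxylic acid (racemic, one enantiomer drawn) | OC(=O)C1=Cc2cc(OCC=C)c(OCC=C)cc2[C@@H](c2ccc(OCC=C)c(OCC=C)c2)[C@@H]1C(=O)O
A5 | alternative 3 | 4,5-bis(allyloxy)-2-[3,4-bis(allyloxy)benzyl]benzaldehyde | O=Cc1cc(OCC=C)c(OCC=C)cc1Cc1ccc(OCC=C)c(OCC=C)c1
A6 | alternative 3 | (E,E)-alpha-hydroxy-alpha′-aryl-o-quinodimethane from A5 | O/C=C1\C=C(OCC=C)C(OCC=C)=C/C1=C\c1ccc(OCC=C)c(OCC=C)c1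
A7 | alternative 3 | 1,2-cis-2,3-trans-3,4-trans Diels–Alder adduct (1S,2S,3R,4S) of A6 and 4 | O[C@@H]1c2cc(OCC=C)c(OCC=C)cc2[C@H](c2ccc(OCC=C)c(OCC=C)c2)[C@H](C(=O)O[C@H](Cc2ccc(OCC=C)c(OCC=C)c2)C(=O)OCC=C)[C@H]1C(=O)O[C@H](Cc1ccc(OCC=C)c(OCC=C)c1)C(=O)OCC=C
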